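The easy step is to divide each last reading by its substrate charge, and that is where I start.

| flask | substrate | coupling partner | free catalyst | time |
|---|---|---|---|---|
| north-west | 250 mM | 750 mM | 20.0 mM |  |
| north-east | 100 mM | 600 mM | 20.0 mM |  |
| north | 500 mM | 750 mM | 20.0 mM |  |
| west | 250 mM | 750 mM | 60.0 mM |  |
| east | 1600 mM | 750 mM | 20.0 mM | 8.5 h |

- north-west run (time / h: [target] / mM): 1.1: 26.0; 2.1: 45.2; 3.2: 65.9; 4.2: 83.7; 5.3: 100.4; 6.4: 113.8; 7.4: 125.3; 8.5: 136.5
- north-east run (time / h: [target] / mM): 1.1: 10.2; 2.1: 15.7; 3.2: 23.4; 4.2: 30.8; 5.3: 35.9; 6.4: 42.5; 7.4: 45.7; 8.5: 50.7
- north run (time / h: [target] / mM): 1.1: 51.4; 2.1: 91.3; 3.2: 130.7; 4.2: 161.2; 5.3: 191.0; 6.4: 219.4; 7.4: 241.3; 8.5: 261.9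
- west run (time / h: [target] / mM): 1.1: 63.4; 2.1: 103.5; 3.2: 138.0; 4.2: 161.4; 5.3: 180.8; 6.4: 196.7; 7.4: 207.0; 8.5: 215.7

(readings scatter by 0.8 mM)

- Overall: substrate + coupling partner -> target, with free catalyst as catalyst.
- Constant volume, constant temperature.
- Bound and free are read together.
- "The second partner" is coupling partner.
- An order is taken over about fifteen percent of the charge, up and down.

- apparent order in [substrate] of the starting rate, round the charge of the north-west run (the rate where two percent of its substrate have turned into target) (one fixed amount of target, the same in the runs compared)
- apparent order in [free catalyst] of the starting rate, round the charge of the north-west run (the rate where two percent of its substrate have turned into target)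
- the north-east run starts with 150 mM less of substrate and of coupling partner than the north-west run, and with no target. Compared where both hold the same amount of substrate, once fifteen percent of what the north-east run was charged with has turned into target, is the north-east run faster, slower or alike (within a tenth)?
- target in the east run at 8.5 h, as a share of the substrate charged

The north run holds twice the substrate of the north-west run, yet the share of substrate turned at 8.5 h barely moves, from 54.6% to 52.4%. That is the bench rule for a pseudo-first-order flask: at one charge of coupling partner and of free catalyst, with the partner in large excess, the share turned by a given time stays nearly the same when the substrate charge changes.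

The border is the ratio of substrate charge to partner charge. It is a third in the north-west run, and 2.13 in the east run, where the coupling partner is the limiting reagent. The rule would ask the east run for 112% of the partner charge, more than the flask holds, and the ceiling on target is 46.9% of the substrate charge.

So I replace each falling curve by its mean. My mean-charge number, the share of substrate turned at 8.5 h divided by the mean remaining shares of substrate and of partner, is read here at a partner charge of 750 mM and 20.0 mM of free catalyst:

| Run | Substrate over partner | Substrate turned | Partner used | Number |
|---|---|---|---|---|
| north-west | 0.333 | 54.6% | 18.2% | 0.826 |
| north | 0.667 | 52.4% | 34.9% | 0.860 |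

I take the north value, whose ratio stands nearer the east run's than the north-west value's does. Holding it for the east run and solving for the share gives 2.35 as a working term and 39.7% of the substrate charge.

The mean has a cost. Integrating a rate proportional to substrate times partner from the north reading gives 0.937 as its constant and 2.89 as its factor, hence 36.6%, which is 3.1 percentage points lower. I commit to the mean value with that margin below it. In the east run the reading to watch is the one at 8.5 h, where by my reckoning the partner used reaches 84.6% of its charge, more than in the north run.

The forecast gives 0.97 (0.88 to 1.03) for the substrate order and 0.88 (0.8 to 0.95) for the free catalyst order. It calls the north-east and north-west runs alike and puts the east run at 39% (33% to 42.5%). One of its grounds reads: “k sags as the partner is used, more in the runs that consume more of it”.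

    2 free catalyst ⇌ catalyst dimer, settled at all times (588.0 /M)
    catalyst dimer + substrate + coupling partner → target + catalyst dimer (19.01 /M²/h)
    substrate + coupling partner → target (0.07380 /M/h)
    free catalyst + coupling partner ⇌ idle catalyst-reagent complex, settled at all times (6.350 /M)

The east run gives 38.6% of its substrate charge, inside the forecast's range. The flask and the forecast part on the free catalyst order, 0.68 against the forecast's 0.88, while the substrate order is 1.0 and the north-east and north-west runs are alike at equal substrate. Read back from that share, the east run's mean-charge number is 0.813, lower than the north run's 0.860. Taken as proportional to time and put on the north-west run, the north number gives half of its substrate turned at 7.19 h, and the simulated time for that run is 7.34 h.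

The numbers in the tables were computed for an exercise, and the scatter is random.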